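**Retrosynthetic overview**

- Target 17 ⇐ cleavage of three Si–O bonds ⇐ prenyl group made from a C8 allyl group by cross-metathesis (16 ⇐ 15). The side chain stays allyl through all cationic steps.
- Flavan 15 ⇐ reductive removal of a C4 carbamate nitrogen from 13 ⇐ ring C closed by an enantioselective oxa-Povarov annulation: an O-aryl oxocarbenium ion (C2=O1+) plus benzyl N-vinylcarbamate as the C3–C4 unit, forming C2–C3 and C4–C4a and setting C2.
- Cation precursor 9 (an acyloxy acetal) ⇐ phenol 5 + α-chlorobenzyl pivalate 8 (from aldehyde 6). Phenol 5 ⇐ Claisen rearrangement of the allyl ether of bis-silylated phloroglucinol.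
- Enabling feature: ring A is a phloroglucinol ring in which C4a lies ortho to O1 and ortho/para to the C5 and C7 oxygens, while C8 is substituted. The unit C2=O1+–C8a=C4a is therefore a cationic 2-oxadiene with a single, highly nucleophilic terminus, and the same three oxygens later let the C4–N bond ionise so that the activating group of the dienophile can be erased.
- Ring order: rings A and B come from commercial arenes; ring C is the only ring formed (step 7).

Key step: step 7

Assumption: flavan numbering is used (O1, C2, C3, C4, C4a, C5–C8, C8a; ring A benzo, ring B the C2 aryl, ring C the dihydropyran). The sense of induction of the chiral acid in step 7 cannot be predicted, so the (R)-acid is written and its mirror image is to be used if a first run gives the (2R) series.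

**Route**

Step 1
Reactants: 1 phloroglucinol
Product: 2 3,5-bis(triisopropylsilyloxy)phenol
Conditions: i-Pr3SiCl (2.0 equiv), imidazole, DMF, 0 °C to rt; chromatography
Reagents that add atoms: triisopropylsilyl chloride, CC(C)[Si](Cl)(C(C)C)C(C)C
Why: Silylation of a phenol; the three hydroxyls of 1 are equivalent, so only the degree of silylation has to be controlled by stoichiometry, and the mono- and tris-silyl ethers should be separable and recyclable.

Step 2
Reactants: 2 3,5-bis(triisopropylsilyloxy)phenol
Product: 3 1-(allyloxy)-3,5-bis(triisopropylsilyloxy)benzene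
Conditions: allyl bromide, K2CO3, acetone, reflux
Reagents that add atoms: allyl bromide, C=CCBr
Why: Williamson ether synthesis on the only free phenol; aryl triisopropylsilyl ethers should tolerate K2CO3 in acetone.

Step 3
Reactants: 3 1-(allyloxy)-3,5-bis(triisopropylsilyloxy)benzene
Product: 5 2-allyl-3,5-bis(triisopropylsilyloxy)phenol, via ortho-dienone 4 (not isolated)
Conditions: N,N-diethylaniline, 190 °C
Reagents that add atoms: none
Why: Aromatic Claisen rearrangement ([3,3]-sigmatropic shift, then tautomerisation of dienone 4); the two ortho positions are equivalent, so one product should form, with the allyl group on the carbon that becomes C8 and the freed hydroxyl as the future O1.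

Step 4
Reactants: 6 3-hydroxy-5-methoxybenzaldehyde
Product: 7 3-methoxy-5-(triisopropylsilyloxy)benzaldehyde
Conditions: i-Pr3SiCl, imidazole, DMF, rt
Reagents that add atoms: triisopropylsilyl chloride, CC(C)[Si](Cl)(C(C)C)C(C)C
Why: Silylation of a phenol; the aldehyde is untouched.

Step 5
Reactants: 7 3-methoxy-5-(triisopropylsilyloxy)benzaldehyde
Product: 8 chloro[3-methoxy-5-(triisopropylsilyloxy)phenyl]methyl pivalate (racemic)
Conditions: t-BuCOCl, ZnCl2 (2 mol%), CH2Cl2, 0 °C to rt; used crude
Reagents that add atoms: pivaloyl chloride, CC(C)(C)C(=O)Cl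
Why: Lewis-acid-catalysed addition of an acyl chloride across an aldehyde C=O (α-chloroalkyl ester formation); the aryl silyl ether should survive catalytic ZnCl2.

Step 6
Reactants: 5 2-allyl-3,5-bis(triisopropylsilyloxy)phenol; 8 chloro[3-methoxy-5-(triisopropylsilyloxy)phenyl]methyl pivalate
Product: 9 [2-allyl-3,5-bis(triisopropylsilyloxy)phenoxy][3-methoxy-5-(triisopropylsilyloxy)phenyl]methyl pivalate (racemic)
Conditions: Cs2CO3, MeCN, 0 °C to rt; chromatography on Et3N-deactivated silica
Reagents that add atoms: none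
Why: O-Alkylation of a phenoxide by an α-chloroalkyl ester (the reaction used to make acyloxyalkyl aryl ethers), with the bulky pivaloyl group suppressing acyl transfer; the new acetal centre is racemic and is erased on ionisation in step 7.

Step 7
Reactants: 9 [2-allyl-3,5-bis(triisopropylsilyloxy)phenoxy][3-methoxy-5-(triisopropylsilyloxy)phenyl]methyl pivalate; 10 benzyl N-vinylcarbamate
Product: 13 benzyl N-[(2S,4S)-8-allyl-2-[3-methoxy-5-(triisopropylsilyloxy)phenyl]-5,7-bis(triisopropylsilyloxy)chroman-4-yl]carbamate, via aryloxycarbenium ion 11 (not isolated), via N-acyliminium ion 12 (not isolated)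
Conditions: (R)-3,3'-bis(2,4,6-triisopropylphenyl)-1,1'-binaphthyl-2,2'-diyl N-(trifluoromethylsulfonyl)phosphoramide (10 mol%), 10 (1.5 equiv, added slowly), 4 Å molecular sieves, toluene, −40 °C
Reagents that add atoms: none
Why: Proposed new method: protonation of the pivalate of racemic 9 by the chiral N-triflylphosphoramide and loss of pivalic acid should give the achiral O-aryl oxocarbenium ion 11 as a contact ion pair with the chiral anion; the terminal carbon of enecarbamate 10 (held to the anion through its N–H) attacks C2 to give N-acyliminium ion 12, and ring A then closes on C4 with loss of a proton, so that C2–C3 and C4–C4a form in one operation and the acid is regenerated. The closest known reaction types are the oxa-Povarov reaction of aryloxycarbenium ions with alkenes promoted by SnCl4 (racemic) and the chiral-phosphoric-acid-catalysed Povarov reaction of N-aryl iminium ions with this same enecarbamate; new here are the control of the oxygen variant by a chiral counter-anion and the acyloxy acetal as cation source. Ring C closes by a 6-exo-trig Friedel–Crafts attack of C4a on the iminium carbon, formally the second bond of an inverse-electron-demand [4+2] cycloaddition of the 2-oxadiene C2=O1–C8a=C4a. C2 is set in the first C–C bond formation by the chiral anion, which shields one face of the planar cation while it hydrogen-bonds the enecarbamate; C4 should follow as cis (2S,4S) through an endo-type closure with both substituents equatorial, and its configuration is of no consequence because C4 becomes CH2 in step 8. The step needs ionisation toward the aryloxycarbenium ion (pivalate is a far better leaving group and a far poorer donor than the phenoxide), closure at C4a only (C8 carries the allyl group and the ortho carbons of ring B could only give a five-membered ring), and attack of the cation by the enecarbamate in preference to the allyl group (a monosubstituted alkene that could only give a primary cation or a seven-membered ring, which is why prenyl is installed later).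

Step 8
Reactants: 13 benzyl N-[(2S,4S)-8-allyl-2-[3-methoxy-5-(triisopropylsilyloxy)phenyl]-5,7-bis(triisopropylsilyloxy)chroman-4-yl]carbamate
Product: 15 (2S)-8-allyl-2-[3-methoxy-5-(triisopropylsilyloxy)phenyl]-5,7-bis(triisopropylsilyloxy)chroman, via chroman-4-yl cation 14 (not isolated)
Conditions: Et3SiH (5 equiv), CF3CO2H–CH2Cl2 (1:4), 0 °C
Reagents that add atoms: none
Why: Ionic hydrogenation: the C4–N bond should ionise as 2,4,6-trialkoxybenzyl carbamates do in CF3CO2H (the benzyl carbamate itself is acid-stable), cation 14 is stabilised by O1 and the C5 and C7 oxygens and is trapped by hydride, the C2–O1 bond does not ionise because ring B carries only meta oxygens, and a monosubstituted alkene is not reduced under these conditions.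

Step 9
Reactants: 15 (2S)-8-allyl-2-[3-methoxy-5-(triisopropylsilyloxy)phenyl]-5,7-bis(triisopropylsilyloxy)chroman
Product: 16 (2S)-2-[3-methoxy-5-(triisopropylsilyloxy)phenyl]-8-(3-methylbut-2-en-1-yl)-5,7-bis(triisopropylsilyloxy)chroman
Conditions: second-generation Grubbs catalyst RuCl2(H2IMes)(PCy3)(=CHPh) (5 mol%), 2-methyl-2-butene–CH2Cl2, 40 °C, sealed tube
Reagents that add atoms: 2-methyl-2-butene, CC=C(C)C
Why: Olefin cross-metathesis of an allyl arene with excess 2-methyl-2-butene, the standard allyl-to-prenyl conversion; the trisubstituted product alkene should not react further.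

Step 10
Reactants: 16 (2S)-2-[3-methoxy-5-(triisopropylsilyloxy)phenyl]-8-(3-methylbut-2-en-1-yl)-5,7-bis(triisopropylsilyloxy)chroman
Product: 17 (2S)-2-(3-hydroxy-5-methoxyphenyl)-8-(3-methylbut-2-en-1-yl)chroman-5,7-diol (CNP0173255.1)
Conditions: Bu4NF (3.5 equiv), AcOH (3.5 equiv), THF, 0 °C to rt
Reagents that add atoms: none
Why: Fluoride-mediated cleavage of the three aryl silyl ethers, buffered with acetic acid so that the electron-rich phenols are not exposed to base and the prenyl group and the C2 centre see no acid.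

**Compound list**

1 | phloroglucinol | Oc1cc(O)cc(O)c1 | starting material
2 | 3,5-bis(triisopropylsilyloxy)phenol | Oc1cc(O[Si](C(C)C)(C(C)C)C(C)C)cc(O[Si](C(C)C)(C(C)C)C(C)C)c1 | intermediate
3 | 1-(allyloxy)-3,5-bis(triisopropylsilyloxy)benzene | C=CCOc1cc(O[Si](C(C)C)(C(C)C)C(C)C)cc(O[Si](C(C)C)(C(C)C)C(C)C)c1 | intermediate
4 | 6-allyl-3,5-bis(triisopropylsilyloxy)cyclohexa-2,4-dien-1-one (racemic, transient, not isolated) | C=CCC1C(=O)C=C(O[Si](C(C)C)(C(C)C)C(C)C)C=C1O[Si](C(C)C)(C(C)C)C(C)C | intermediate
5 | 2-allyl-3,5-bis(triisopropylsilyloxy)phenol | C=CCc1c(O)cc(O[Si](C(C)C)(C(C)C)C(C)C)cc1O[Si](C(C)C)(C(C)C)C(C)C | intermediate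
6 | 3-hydroxy-5-methoxybenzaldehyde | COc1cc(O)cc(C=O)c1 | starting material
7 | 3-methoxy-5-(triisopropylsilyloxy)benzaldehyde | COc1cc(O[Si](C(C)C)(C(C)C)C(C)C)cc(C=O)c1 | intermediate
8 | chloro[3-methoxy-5-(triisopropylsilyloxy)phenyl]methyl pivalate (racemic) | COc1cc(O[Si](C(C)C)(C(C)C)C(C)C)cc(C(Cl)OC(=O)C(C)(C)C)c1 | intermediate
9 | [2-allyl-3,5-bis(triisopropylsilyloxy)phenoxy][3-methoxy-5-(triisopropylsilyloxy)phenyl]methyl pivalate (racemic) | COc1cc(O[Si](C(C)C)(C(C)C)C(C)C)cc(C(OC(=O)C(C)(C)C)Oc2cc(O[Si](C(C)C)(C(C)C)C(C)C)cc(O[Si](C(C)C)(C(C)C)C(C)C)c2CC=C)c1 | intermediate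
10 | benzyl N-vinylcarbamate | C=CNC(=O)OCc1ccccc1 | starting material
11 | O-aryl oxocarbenium ion of 9 (cation of the chiral ion pair, not isolated) | COc1cc(O[Si](C(C)C)(C(C)C)C(C)C)cc(C=[O+]c2cc(O[Si](C(C)C)(C(C)C)C(C)C)cc(O[Si](C(C)C)(C(C)C)C(C)C)c2CC=C)c1 | intermediate
12 | (S)-N-acyliminium ion after the first C–C bond formation (not isolated) | COc1cc(O[Si](C(C)C)(C(C)C)C(C)C)cc([C@H](CC=[NH+]C(=O)OCc2ccccc2)Oc2cc(O[Si](C(C)C)(C(C)C)C(C)C)cc(O[Si](C(C)C)(C(C)C)C(C)C)c2CC=C)c1 | intermediate
13 | benzyl N-[(2S,4S)-8-allyl-2-[3-methoxy-5-(triisopropylsilyloxy)phenyl]-5,7-bis(triisopropylsilyloxy)chroman-4-yl]carbamate | COc1cc(O[Si](C(C)C)(C(C)C)C(C)C)cc([C@@H]2C[C@H](NC(=O)OCc4ccccc4)c3c(O[Si](C(C)C)(C(C)C)C(C)C)cc(O[Si](C(C)C)(C(C)C)C(C)C)c(CC=C)c3O2)c1 | intermediate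
14 | (2S)-chroman-4-yl cation from 13 (not isolated) | COc1cc(O[Si](C(C)C)(C(C)C)C(C)C)cc([C@@H]2C[CH+]c3c(O[Si](C(C)C)(C(C)C)C(C)C)cc(O[Si](C(C)C)(C(C)C)C(C)C)c(CC=C)c3O2)c1 | intermediate
15 | (2S)-8-allyl-2-[3-methoxy-5-(triisopropylsilyloxy)phenyl]-5,7-bis(triisopropylsilyloxy)chroman | COc1cc(O[Si](C(C)C)(C(C)C)C(C)C)cc([C@@H]2CCc3c(O[Si](C(C)C)(C(C)C)C(C)C)cc(O[Si](C(C)C)(C(C)C)C(C)C)c(CC=C)c3O2)c1 | intermediate
16 | (2S)-2-[3-methoxy-5-(triisopropylsilyloxy)phenyl]-8-(3-methylbut-2-en-1-yl)-5,7-bis(triisopropylsilyloxy)chroman | COc1cc(O[Si](C(C)C)(C(C)C)C(C)C)cc([C@@H]2CCc3c(O[Si](C(C)C)(C(C)C)C(C)C)cc(O[Si](C(C)C)(C(C)C)C(C)C)c(CC=C(C)C)c3O2)c1 | intermediate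
17 | (2S)-2-(3-hydroxy-5-methoxyphenyl)-8-(3-methylbut-2-en-1-yl)chroman-5,7-diol | COc1cc(O)cc([C@@H]2CCc3c(O)cc(O)c(CC=C(C)C)c3O2)c1 | target

**Step count**

Total steps: 10. Longest linear sequence: 8 (steps 1, 2, 3, 6, 7, 8, 9, 10).

**Steps most likely to fail**

1. Step 7. What may go wrong: poor facial discrimination within the ion pair of 11, giving low enantiomeric purity at C2; or protonation of the enecarbamate itself, followed by its oligomerisation or by aminoalkylation of ring A. The fallback uses known chemistry and closes ring C at O1–C2 instead. It sets out from 7 and 5 and comes back at 15. Vinylmagnesium bromide (THF, −78 °C) should add to aldehyde 7 to give 1-[3-methoxy-5-(triisopropylsilyloxy)phenyl]prop-2-en-1-ol F1. Oxidation with MnO2 (CH2Cl2, rt) should give the aryl vinyl ketone 1-[3-methoxy-5-(triisopropylsilyloxy)phenyl]prop-2-en-1-one F2. Friedel–Crafts conjugate addition of phenol 5 (Sc(OTf)3 catalyst, MeCN, 0 °C) is expected at the carbon ortho to the hydroxyl, the only nucleophilic carbon not flanked by two silyloxy groups, to give 3-[3-allyl-2-hydroxy-4,6-bis(triisopropylsilyloxy)phenyl]-1-[3-methoxy-5-(triisopropylsilyloxy)phenyl]propan-1-one F3. Noyori asymmetric transfer hydrogenation (RuCl[(R,R)-TsDPEN](p-cymene), HCO2H–Et3N, rt), which leaves the allyl group alone, should give (1R)-3-[3-allyl-2-hydroxy-4,6-bis(triisopropylsilyloxy)phenyl]-1-[3-methoxy-5-(triisopropylsilyloxy)phenyl]propan-1-ol F4. Mitsunobu cyclisation (PPh3, diisopropyl azodicarboxylate, THF, 0 °C) with inversion at the carbinol carbon should then give 15, and the route continues with step 9.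

2. Step 6. What may go wrong: C-alkylation of the ambident phenoxide by the easily ionised chloride, acyl transfer from 8 to the phenoxide, or decomposition of the acyloxy acetal on isolation. The fallback makes the cation precursor from an aryl ester. It sets out from 7 and 5 and comes back at 13. Pinnick oxidation of 7 (NaClO2, NaH2PO4, 2-methyl-2-butene, t-BuOH–H2O) should give 3-methoxy-5-(triisopropylsilyloxy)benzoic acid F5. Esterification with 5 (1-ethyl-3-(3-dimethylaminopropyl)carbodiimide hydrochloride, 4-(dimethylamino)pyridine, CH2Cl2) should give 2-allyl-3,5-bis(triisopropylsilyloxy)phenyl 3-methoxy-5-(triisopropylsilyloxy)benzoate F6. Reductive acetylation (i-Bu2AlH, CH2Cl2, −78 °C; then Ac2O, pyridine, 4-(dimethylamino)pyridine, −78 °C to rt) should give [2-allyl-3,5-bis(triisopropylsilyloxy)phenoxy][3-methoxy-5-(triisopropylsilyloxy)phenyl]methyl acetate F7. F7 is put through the conditions of step 7 in place of 9, losing acetic acid instead of pivalic acid, and should give 13.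

3. Step 8. What may go wrong: slow ionisation of the C4–N bond; loss of a C3 proton from cation 14 to a flav-3-ene that can disproportionate under acid and erode the C2 centre; or acid-induced desilylation followed by cyclisation of a freed phenol onto the allyl group. The fallback cleaves the C–N bond by a radical pathway instead of a cationic one. It sets out from 13 and comes back at 15. Me3SiI (from Me3SiCl and NaI, MeCN, 0 °C; MeOH quench) should cleave the benzyl carbamate to (2S,4S)-8-allyl-2-[3-methoxy-5-(triisopropylsilyloxy)phenyl]-5,7-bis(triisopropylsilyloxy)chroman-4-amine F8. Deamination of this primary amine with the anomeric amide N-(benzyloxy)-N-(pivaloyloxy)-4-(trifluoromethyl)benzamide (THF, 45 °C), with loss of dinitrogen, should give 15 without touching C2.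

**Further compounds**

F1 | step 7 | 1-[3-methoxy-5-(triisopropylsilyloxy)phenyl]prop-2-en-1-ol (racemic) | COc1cc(O[Si](C(C)C)(C(C)C)C(C)C)cc(C(O)C=C)c1
F2 | step 7 | 1-[3-methoxy-5-(triisopropylsilyloxy)phenyl]prop-2-en-1-one | COc1cc(O[Si](C(C)C)(C(C)C)C(C)C)cc(C(=O)C=C)c1
F3 | step 7 | 3-[3-allyl-2-hydroxy-4,6-bis(triisopropylsilyloxy)phenyl]-1-[3-methoxy-5-(triisopropylsilyloxy)phenyl]propan-1-one | COc1cc(O[Si](C(C)C)(C(C)C)C(C)C)cc(C(=O)CCc2c(O)c(CC=C)c(O[Si](C(C)C)(C(C)C)C(C)C)cc2O[Si](C(C)C)(C(C)C)C(C)C)c1
F4 | step 7 | (1R)-3-[3-allyl-2-hydroxy-4,6-bis(triisopropylsilyloxy)phenyl]-1-[3-methoxy-5-(triisopropylsilyloxy)phenyl]propan-1-ol | COc1cc(O[Si](C(C)C)(C(C)C)C(C)C)cc([C@H](O)CCc2c(O)c(CC=C)c(O[Si](C(C)C)(C(C)C)C(C)C)cc2O[Si](C(C)C)(C(C)C)C(C)C)c1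
F5 | step 6 | 3-methoxy-5-(triisopropylsilyloxy)benzoic acid | COc1cc(O[Si](C(C)C)(C(C)C)C(C)C)cc(C(=O)O)c1
F6 | step 6 | 2-allyl-3,5-bis(triisopropylsilyloxy)phenyl 3-methoxy-5-(triisopropylsilyloxy)benzoate | COc1cc(O[Si](C(C)C)(C(C)C)C(C)C)cc(C(=O)Oc2cc(O[Si](C(C)C)(C(C)C)C(C)C)cc(O[Si](C(C)C)(C(C)C)C(C)C)c2CC=C)c1
F7 | step 6 | [2-allyl-3,5-bis(triisopropylsilyloxy)phenoxy][3-methoxy-5-(triisopropylsilyloxy)phenyl]methyl acetate (racemic) | COc1cc(O[Si](C(C)C)(C(C)C)C(C)C)cc(C(OC(C)=O)Oc2cc(O[Si](C(C)C)(C(C)C)C(C)C)cc(O[Si](C(C)C)(C(C)C)C(C)C)c2CC=C)c1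
F8 | step 8 | (2S,4S)-8-allyl-2-[3-methoxy-5-(triisopropylsilyloxy)phenyl]-5,7-bis(triisopropylsilyloxy)chroman-4-amine | COc1cc(O[Si](C(C)C)(C(C)C)C(C)C)cc([C@@H]2C[C@H](N)c3c(O[Si](C(C)C)(C(C)C)C(C)C)cc(O[Si](C(C)C)(C(C)C)C(C)C)c(CC=C)c3O2)c1
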